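**Retrosynthetic overview**

- The target is (2S)-5-hydroxy-2-(4-hydroxyphenyl)-7-methoxy-6,8-bis(3-methylbut-2-enyl)chroman-4-one. Ring C is opened at O1–C2 (retro oxa-Michael) to a 2',6'-dihydroxy-4'-methoxy-3',5'-diprenylchalcone; C2 is set by catalyst control, and the O7 methyl is put on the unchelated para hydroxyl beforehand.
- The strategy rests on ring A: all six carbons are substituted, and at the chalcone stage the ring has a mirror plane through C7 and C4a. C6 and C8 each carry a prenyl group between two oxygenated carbons.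
- Ring A is cut at C6–C7 and C4a–C8a. C4a–C5–C6(prenyl) comes from a 1,3-bis(silyloxy)diene made from 6-methylhept-5-en-2-one; C7–C8(prenyl)–C8a comes from prenylmalonyl dichloride. No aromatic prenylation is needed.
- The diene is made from the kinetic enolate of the ketone and a silyl-protected 4-coumaroyl donor; the dichloride from diethyl malonate and prenyl bromide.
- Ring order: ring B is bought, ring A is built in step 8, ring C is closed in step 10.

Key step: step 8

Assumption: the enol ether double bonds of 7, 8 and 14 are drawn Z; their geometry does not matter for the annulation because both carbons end up in the aromatic ring, and a mixture of isomers would serve equally.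
Assumption: the quinidine-derived thiourea is taken to give the 2S product; if the sense of induction is the opposite, the quinine-derived pseudoenantiomer is used in the same way.

**Route**

Step 1
Reactants: 1 (E)-4-hydroxycinnamic acid
Product: 3 (E)-3-[4-(triisopropylsilyloxy)phenyl]prop-2-enoic acid, via silyl ester silyl ether 2 (not isolated)
Conditions: iPr3SiCl (2.3 equiv), imidazole (5 equiv), DMF, rt; then K2CO3 (1.5 equiv), THF/MeOH/H2O, 0 °C; cold 1 M HCl to pH 3
Reagents that add atoms: triisopropylsilyl chloride, CC(C)[Si](Cl)(C(C)C)C(C)C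
Why: Imidazole-mediated silylation covers both acidic OH groups, and mild basic hydrolysis then cleaves only the far more labile silyl ester, leaving the aryl silyl ether.

Step 2
Reactants: 3 (E)-3-[4-(triisopropylsilyloxy)phenyl]prop-2-enoic acid
Product: 4 (E)-1-(benzotriazol-1-yl)-3-[4-(triisopropylsilyloxy)phenyl]prop-2-en-1-one
Conditions: 1H-benzotriazole (4 equiv), SOCl2 (1.05 equiv), CH2Cl2, rt
Reagents that add atoms: 1H-benzotriazole, c1ccc2[nH]nnc2c1
Why: Katritzky N-acylbenzotriazole formation gives a stable, neutral acyl donor that acylates ketone enolates at carbon, with the excess benzotriazole buffering the HCl.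

Step 3
Reactants: 4 (E)-1-(benzotriazol-1-yl)-3-[4-(triisopropylsilyloxy)phenyl]prop-2-en-1-one; 5 6-methylhept-5-en-2-one
Product: 6 (E)-9-methyl-1-[4-(triisopropylsilyloxy)phenyl]deca-1,8-diene-3,5-dione
Conditions: 5 (2.0 equiv), LiN(iPr)2 (2.0 equiv), THF, −78 °C; then 4 (1.0 equiv), −78 → −20 °C; aq. NH4Cl
Reagents that add atoms: none
Why: LiN(iPr)2 at −78 °C deprotonates the methyl group of 5 (kinetic enolate), and this enolate is C-acylated by the acylbenzotriazole in a crossed Claisen condensation, the second equivalent of enolate taking the acidic proton of the β-diketone.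

Step 4
Reactants: 6 (E)-9-methyl-1-[4-(triisopropylsilyloxy)phenyl]deca-1,8-diene-3,5-dione
Product: 8 (1E,3Z,5Z)-9-methyl-1-[4-(triisopropylsilyloxy)phenyl]-3,5-bis(trimethylsilyloxy)deca-1,3,5,8-tetraene, via monosilyl enol ether 7 (not isolated)
Conditions: Me3SiOTf (2.3 equiv), Et3N (3 equiv), Et2O, 0 °C → rt; pentane extraction under argon, no aqueous work-up, used at once
Reagents that add atoms: trimethylsilyl trifluoromethanesulfonate, C[Si](C)(C)OS(=O)(=O)C(F)(F)F
Why: Twofold silyl enol ether formation by soft enolisation can only enolise toward C6, because the cinnamoyl flank has no α-hydrogen, so a single constitutional bis(silyloxy)diene should result.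

Step 5
Reactants: 9 diethyl malonate; 10 prenyl bromide (1-bromo-3-methylbut-2-ene)
Product: 11 diethyl 2-(3-methylbut-2-enyl)malonate
Conditions: NaOEt (1.0 equiv), 9 (1.5 equiv), EtOH, 0 °C → rt
Reagents that add atoms: none
Why: Malonic ester alkylation (SN2 on the primary allylic bromide), with excess malonate to suppress dialkylation.

Step 6
Reactants: 11 diethyl 2-(3-methylbut-2-enyl)malonate
Product: 12 2-(3-methylbut-2-enyl)malonic acid
Conditions: KOH (2.5 equiv), EtOH/H2O, rt; then 1 M HCl, 0 °C, pH 2
Reagents that add atoms: potassium hydroxide, [K+].[OH-]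
Why: Saponification at room temperature with cold acidification avoids decarboxylation of the malonic acid and acid damage to the prenyl alkene.

Step 7
Reactants: 12 2-(3-methylbut-2-enyl)malonic acid
Product: 13 2-(3-methylbut-2-enyl)malonyl dichloride
Conditions: 1-chloro-N,N,2-trimethylprop-1-en-1-amine (2.2 equiv), CH2Cl2, 0 °C → rt; bulb-to-bulb distillation
Reagents that add atoms: 1-chloro-N,N,2-trimethylprop-1-en-1-amine, CC(C)=C(Cl)N(C)C
Why: Acid chloride formation with the Ghosez reagent is neutral and releases no HCl, so the trisubstituted alkene is not hydrochlorinated.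

Step 8
Reactants: 8 (1E,3Z,5Z)-9-methyl-1-[4-(triisopropylsilyloxy)phenyl]-3,5-bis(trimethylsilyloxy)deca-1,3,5,8-tetraene; 13 2-(3-methylbut-2-enyl)malonyl dichloride
Product: 15 (E)-1-[2,4,6-trihydroxy-3,5-bis(3-methylbut-2-enyl)phenyl]-3-[4-(triisopropylsilyloxy)phenyl]prop-2-en-1-one, via C6-acylated acid chloride 14 (not isolated)
Conditions: 8 added slowly to 13 (1.1 equiv), CH2Cl2 (0.02 M), −78 °C; Me3SiOTf (0.2 equiv), 2,6-di-tert-butyl-4-methylpyridine (0.3 equiv), −78 → 0 °C; then MeOH, aq. citric acid
Reagents that add atoms: none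
Why: Proposed new method: the terminal carbon C6 of the bis(silyloxy)diene, its most nucleophilic site, attacks one acid chloride of 13 with loss of Me3SiCl to give 14, whose remaining enol silane carbon C4a then attacks the second acid chloride (activated as the acyl triflate by catalytic Me3SiOTf), and the resulting 2-acylcyclohexane-1,3,5-trione tautomerises to the phloroglucinol. The closest known reaction types are the formal [3+3] cyclisation of 1,3-bis(silyloxy)dienes with 1,3-dielectrophiles, the acylation of such dienes at the terminal carbon by acid chlorides, and the annulation of silyl enol ethers with malonyl dichlorides. Ring A is closed by a 6-(enolexo)-exo-trig C-acylation that forms C4a–C8a after the intermolecular C6–C7 bond. No stereocentre is created, and the two CH centres of 14 disappear on aromatisation. The step needs attack by C6 before C4a and closure through C4a instead of O5; the first follows from the diene having one enolisable flank and its largest coefficient at the terminus, the second from keeping the C4=C4a enol silane intact in a base-free, Lewis acidic medium where enol silanes acylate at carbon, with aromatisation making the carbon closure irreversible. The hindered pyridine traps triflic acid so that the prenyl groups do not cyclise onto the neighbouring phenols.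

Step 9
Reactants: 15 (E)-1-[2,4,6-trihydroxy-3,5-bis(3-methylbut-2-enyl)phenyl]-3-[4-(triisopropylsilyloxy)phenyl]prop-2-en-1-one
Product: 16 (E)-1-[2,6-dihydroxy-4-methoxy-3,5-bis(3-methylbut-2-enyl)phenyl]-3-[4-(triisopropylsilyloxy)phenyl]prop-2-en-1-one
Conditions: MeOH (1.05 equiv), PPh3 (1.1 equiv), diisopropyl azodicarboxylate (1.1 equiv), THF, 0 °C
Reagents that add atoms: methanol, CO
Why: Mitsunobu etherification alkylates the most acidic phenol, which is the 4'-hydroxyl para to the carbonyl and not hydrogen-bonded, while the ortho hydroxyls are less acidic and one is held in the chelate.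

Step 10
Reactants: 16 (E)-1-[2,6-dihydroxy-4-methoxy-3,5-bis(3-methylbut-2-enyl)phenyl]-3-[4-(triisopropylsilyloxy)phenyl]prop-2-en-1-one
Product: 17 (2S)-5-hydroxy-7-methoxy-6,8-bis(3-methylbut-2-enyl)-2-[4-(triisopropylsilyloxy)phenyl]chroman-4-one
Conditions: 9-amino-9-deoxy-epi-quinidine N-[3,5-bis(trifluoromethyl)phenyl]thiourea (10 mol %), toluene, −20 °C
Reagents that add atoms: none
Why: Enantioselective intramolecular oxa-Michael addition (6-endo-trig) under bifunctional cinchona thiourea catalysis, in which the quinuclidine activates one of the two equivalent ortho phenols and the thiourea binds the enone carbonyl so that oxygen adds to the Si face of C-β to give 2S, the low temperature and apolar solvent holding back the uncatalysed closure and the retro reaction.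

Step 11
Reactants: 17 (2S)-5-hydroxy-7-methoxy-6,8-bis(3-methylbut-2-enyl)-2-[4-(triisopropylsilyloxy)phenyl]chroman-4-one
Product: 18 (2S)-5-hydroxy-2-(4-hydroxyphenyl)-7-methoxy-6,8-bis(3-methylbut-2-enyl)chroman-4-one
Conditions: (nBu)4NF (1.2 equiv), AcOH (1.5 equiv), THF, 0 °C
Reagents that add atoms: none
Why: Fluoride desilylation of the aryl silyl ether, buffered with acetic acid so that the 5-hydroxyflavanone does not open by base-induced retro oxa-Michael reaction and C2 keeps its configuration; the prenyl groups and the methyl ether are inert.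

**Compound list**

1 | (E)-4-hydroxycinnamic acid | OC(=O)/C=C/c1ccc(O)cc1 | starting material
2 | triisopropylsilyl (E)-3-[4-(triisopropylsilyloxy)phenyl]prop-2-enoate | CC(C)[Si](OC(=O)/C=C/c1ccc(O[Si](C(C)C)(C(C)C)C(C)C)cc1)(C(C)C)C(C)C | intermediate
3 | (E)-3-[4-(triisopropylsilyloxy)phenyl]prop-2-enoic acid | OC(=O)/C=C/c1ccc(O[Si](C(C)C)(C(C)C)C(C)C)cc1 | intermediate
4 | (E)-1-(benzotriazol-1-yl)-3-[4-(triisopropylsilyloxy)phenyl]prop-2-en-1-one | O=C(/C=C/c1ccc(O[Si](C(C)C)(C(C)C)C(C)C)cc1)n1nnc2ccccc21 | intermediate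
5 | 6-methylhept-5-en-2-one | CC(=O)CCC=C(C)C | starting material
6 | (E)-9-methyl-1-[4-(triisopropylsilyloxy)phenyl]deca-1,8-diene-3,5-dione | CC(C)=CCCC(=O)CC(=O)/C=C/c1ccc(O[Si](C(C)C)(C(C)C)C(C)C)cc1 | intermediate
7 | (1E,3Z)-9-methyl-1-[4-(triisopropylsilyloxy)phenyl]-3-(trimethylsilyloxy)deca-1,3,8-trien-5-one | CC(C)=CCCC(=O)/C=C(O[Si](C)(C)C)/C=C/c1ccc(O[Si](C(C)C)(C(C)C)C(C)C)cc1 | intermediate
8 | (1E,3Z,5Z)-9-methyl-1-[4-(triisopropylsilyloxy)phenyl]-3,5-bis(trimethylsilyloxy)deca-1,3,5,8-tetraene | CC(C)=CC/C=C(\O[Si](C)(C)C)/C=C(\O[Si](C)(C)C)/C=C/c1ccc(O[Si](C(C)C)(C(C)C)C(C)C)cc1 | intermediate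
9 | diethyl malonate | CCOC(=O)CC(=O)OCC | starting material
10 | prenyl bromide (1-bromo-3-methylbut-2-ene) | CC(C)=CCBr | starting material
11 | diethyl 2-(3-methylbut-2-enyl)malonate | CCOC(=O)C(CC=C(C)C)C(=O)OCC | intermediate
12 | 2-(3-methylbut-2-enyl)malonic acid | OC(=O)C(CC=C(C)C)C(=O)O | intermediate
13 | 2-(3-methylbut-2-enyl)malonyl dichloride | CC(C)=CCC(C(=O)Cl)C(=O)Cl | intermediate
14 | (6Z,8E)-2,4-bis(3-methylbut-2-enyl)-3,5-dioxo-9-[4-(triisopropylsilyloxy)phenyl]-7-(trimethylsilyloxy)nona-6,8-dienoyl chloride | CC(C)=CCC(C(=O)Cl)C(=O)C(CC=C(C)C)C(=O)/C=C(O[Si](C)(C)C)/C=C/c1ccc(O[Si](C(C)C)(C(C)C)C(C)C)cc1 | intermediate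
15 | (E)-1-[2,4,6-trihydroxy-3,5-bis(3-methylbut-2-enyl)phenyl]-3-[4-(triisopropylsilyloxy)phenyl]prop-2-en-1-one | Oc1c(CC=C(C)C)c(O)c(C(=O)/C=C/c2ccc(O[Si](C(C)C)(C(C)C)C(C)C)cc2)c(O)c1CC=C(C)C | intermediate
16 | (E)-1-[2,6-dihydroxy-4-methoxy-3,5-bis(3-methylbut-2-enyl)phenyl]-3-[4-(triisopropylsilyloxy)phenyl]prop-2-en-1-one | COc1c(CC=C(C)C)c(O)c(C(=O)/C=C/c2ccc(O[Si](C(C)C)(C(C)C)C(C)C)cc2)c(O)c1CC=C(C)C | intermediate
17 | (2S)-5-hydroxy-7-methoxy-6,8-bis(3-methylbut-2-enyl)-2-[4-(triisopropylsilyloxy)phenyl]chroman-4-one | COc1c(CC=C(C)C)c(O)c2c(c1CC=C(C)C)O[C@H](c1ccc(O[Si](C(C)C)(C(C)C)C(C)C)cc1)CC2=O | intermediate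
18 | (2S)-5-hydroxy-2-(4-hydroxyphenyl)-7-methoxy-6,8-bis(3-methylbut-2-enyl)chroman-4-one | COc1c(CC=C(C)C)c(O)c2c(c1CC=C(C)C)O[C@H](c1ccc(O)cc1)CC2=O | target

**Step count**

Total: 11 steps. Longest linear sequence: 8 steps (1, 2, 3, 4, 8, 9, 10, 11).

**Steps most likely to fail**

1. Step 8 (annulation). The ring may close through oxygen O5 instead of carbon C4a (lactonisation in place of benzannulation), the two bifunctional partners may oligomerise, or a prenyl group may cyclise onto a neighbouring phenol under acid. The fallback uses known chemistry, sets out from diene 8 and diester 11, and returns at 15. Diester 11 is half-saponified (KOH, 1.0 equiv, EtOH, 0 °C) to 2-(ethoxycarbonyl)-5-methylhex-4-enoic acid F1. The Ghosez reagent converts this into ethyl 2-(chlorocarbonyl)-5-methylhex-4-enoate F2. F2 acylates 8 at its terminal carbon only (CH2Cl2, Me3SiOTf 0.3 equiv, −78 → 0 °C), which is the known reaction of bis(silyloxy)dienes with acid chlorides, malonic half-ester chlorides included. Aqueous work-up gives ethyl (E)-2,4-bis(3-methylbut-2-enyl)-3,5,7-trioxo-9-[4-(triisopropylsilyloxy)phenyl]non-8-enoate F3. The C4a–C8a bond is then made separately by a base-mediated Claisen cyclisation of this 3,5,7-triketo ester (Mg(OCH3)2, MeOH/THF, 0 °C → rt, then cold dilute acid), the known route from such esters to acylphloroglucinols, giving 15.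

2. Step 10 (enantioselective ring closure). Facial selectivity may be poor on a chalcone without an extra activating group, the uncatalysed closure may compete, and the product may erode by reversible ring opening. The fallback sets out from 16 and returns at 17. Chalcone 16 is closed without stereocontrol (NaOAc, EtOH, 60 °C) to racemic 5-hydroxy-7-methoxy-6,8-bis(3-methylbut-2-enyl)-2-[4-(triisopropylsilyloxy)phenyl]chroman-4-one F4. F4 is resolved by asymmetric transfer hydrogenation, a kinetic resolution known for flavanones (RuCl(p-cymene)[(R,R)-TsDPEN], HCO2H/Et3N 5:2, EtOAc, rt, to about half conversion). By analogy with 4-chromanones this catalyst should reduce the 2R ketone to (2R,4R)-7-methoxy-6,8-bis(3-methylbut-2-enyl)-2-[4-(triisopropylsilyloxy)phenyl]chromane-4,5-diol F5, leaving 17 to be separated by chromatography.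

3. Step 9 (regioselective methylation). Methylation may occur at an ortho hydroxyl, over-methylation may follow, and the basic Mitsunobu betaine may trigger premature racemic ring closure. The fallback sets out from 15 and returns at 17, changing the order so that chelation distinguishes the hydroxyls. The thiourea-catalysed oxa-Michael closure of step 10 is run on 15 itself to give (2S)-5,7-dihydroxy-6,8-bis(3-methylbut-2-enyl)-2-[4-(triisopropylsilyloxy)phenyl]chroman-4-one F6. In F6 the 5-hydroxyl is locked in the hydrogen bond to the ketone, so trimethylsilyldiazomethane (MeOH/toluene, rt, neutral conditions that do not open the flavanone) should methylate only the 7-hydroxyl and give 17.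

**Further compounds**

F1 | step 8 | 2-(ethoxycarbonyl)-5-methylhex-4-enoic acid | CCOC(=O)C(CC=C(C)C)C(=O)O
F2 | step 8 | ethyl 2-(chlorocarbonyl)-5-methylhex-4-enoate | CCOC(=O)C(CC=C(C)C)C(=O)Cl
F3 | step 8 | ethyl (E)-2,4-bis(3-methylbut-2-enyl)-3,5,7-trioxo-9-[4-(triisopropylsilyloxy)phenyl]non-8-enoate | CCOC(=O)C(CC=C(C)C)C(=O)C(CC=C(C)C)C(=O)CC(=O)/C=C/c1ccc(O[Si](C(C)C)(C(C)C)C(C)C)cc1
F4 | step 10 | racemic 5-hydroxy-7-methoxy-6,8-bis(3-methylbut-2-enyl)-2-[4-(triisopropylsilyloxy)phenyl]chroman-4-one | COc1c(CC=C(C)C)c(O)c2c(c1CC=C(C)C)OC(c1ccc(O[Si](C(C)C)(C(C)C)C(C)C)cc1)CC2=O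
F5 | step 10 | (2R,4R)-7-methoxy-6,8-bis(3-methylbut-2-enyl)-2-[4-(triisopropylsilyloxy)phenyl]chromane-4,5-diol | COc1c(CC=C(C)C)c(O)c2c(c1CC=C(C)C)O[C@@H](c1ccc(O[Si](C(C)C)(C(C)C)C(C)C)cc1)C[C@H]2O
F6 | step 9 | (2S)-5,7-dihydroxy-6,8-bis(3-methylbut-2-enyl)-2-[4-(triisopropylsilyloxy)phenyl]chroman-4-one | Oc1c(CC=C(C)C)c(O)c2c(c1CC=C(C)C)O[C@H](c1ccc(O[Si](C(C)C)(C(C)C)C(C)C)cc1)CC2=O
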